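The cyclopentane ring of the daucane core hides 3-methylcyclopent-2-enone: C4 is its carbonyl carbon, C5 its α-carbon and the methyl-bearing quaternary C1 its β-carbon. Both arms of the seven-membered ring therefore leave from the C1–C5 fusion bond, C10 as a nucleophile and C6 as an electrophile. One copper-catalysed operation attaches a 1-silylvinyl unit (C10–C9) to C1 and, through the resulting enolate, but-2-ynal (C6–C8 plus the C8 methyl) to C5. This fixes the absolute configuration at C1 and the trans fusion without closing a ring. The precursors are just the achiral enone, a vinylalane and an ynal. Only the C8–C9 bond then remains, made by chromium-mediated closure.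

Key step: step 3

Remark: daucane numbering is used throughout (C1 quaternary fusion carbon, C2–C3 ring CH2CH2, C4 isopropyl carbinol, C5 fusion CH, C6 ester carbinol, C7=C8 alkene, C9 ketone, C10 CH2). It is assumed that the ligand enantiomer giving (1S)-6 can be chosen for the NHC–copper catalyst.

Step 1
Reactants: 1 trimethylsilylacetylene
Product: 2 diisobutyl[1-(trimethylsilyl)vinyl]alane (kept as a stock solution)
Conditions: DIBAL-H (1.0 equiv), hexanes/THF, 55 °C
Reagents that add atoms: diisobutylaluminium hydride, CC(C)C[AlH]CC(C)C
Why: Syn hydroalumination of a silylalkyne places hydride on the terminal carbon and aluminium on the silicon-bearing carbon, where the α-silyl group stabilises the C–Al bond, so the geminal Si/Al alkenyl reagent forms regioselectively.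

Step 2
Reactants: 3 but-2-yn-1-ol
Product: 4 but-2-ynal
Conditions: activated MnO2, CH2Cl2, rt; filter, dry over 4 Å MS, use as a titrated solution
Reagents that add atoms: none
Why: Manganese dioxide oxidation is selective for propargylic alcohols, stops at the aldehyde, and after filtration leaves a metal-free solution of the volatile ynal.

Step 3
Reactants: 5 3-methylcyclopent-2-en-1-one; 2 diisobutyl[1-(trimethylsilyl)vinyl]alane; 4 but-2-ynal
Product: 7 (2S,3S)-2-(1-hydroxybut-2-yn-1-yl)-3-methyl-3-[1-(trimethylsilyl)vinyl]cyclopentan-1-one as a mixture of C6 epimers (daucane 1S,5S; side chain trans to the silylvinyl group), via aluminium enolate 6 (not isolated)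
Conditions: Cu(OTf)2 (5 mol %), chiral sulfonate-tethered bidentate NHC·Ag(I) complex (2.5 mol %), 2 (1.3 equiv), THF, −30 °C; then 4 (3 equiv), −78 → −30 °C; aq. Rochelle salt
Reagents that add atoms: none
Why: Alkenyl transfer from aluminium to the NHC–copper centre, π-complexation of the aluminium-activated enone, addition at C1 and reductive elimination form C1–C10 and release the diisobutylaluminium enolate 6 with its double bond locked between C4 and C5; 6 then binds the ynal at aluminium and attacks its carbonyl through a closed six-membered transition state to form C5–C6. The first half is the established NHC–Cu-catalysed enantioselective conjugate addition of silyl-substituted vinylaluminium reagents to β-substituted cyclopentenones, and the second half is the classical tandem conjugate addition–aldol capture of a metal enolate, run here with a slim and very electrophilic aldehyde because the enolate carbon adjoins a quaternary centre. No ring is closed. C1 is set by the chiral NHC ligand (enantioface of the enone); C5 is set by approach of the aldehyde to the enolate face opposite the large 1-silylvinyl group, which leaves C6 and C10 trans, also the more stable arrangement; C6 is not relied upon, although a chair Zimmerman–Traxler state should favour the anti aldol that carries the natural configuration, and both epimers converge at ynone 11. The step needs 1,4- over 1,2-addition and alkenyl over isobutyl transfer (copper and the faster-migrating sp2 ligand), no enolate equilibration (covalent Al–O bond at low temperature) and 1,2- rather than 1,4-attack on the ynal (aluminium-templated transition state and methyl-capped alkyne); excess ynal compensates for what surplus alane consumes.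

Step 4
Reactants: 7 aldol (C6 epimers)
Product: 8 C6 triethylsilyl ether of 7 (1S,5S; C6 epimers)
Conditions: TESOTf (1.1 equiv), 2,6-lutidine, CH2Cl2, −78 °C
Reagents that add atoms: triethylsilyl triflate, CC[Si](CC)(CC)OS(=O)(=O)C(F)(F)F
Why: O-silylation with a silyl triflate and a hindered base is fast at −78 °C, so the β-hydroxy ketone is capped before retro-aldol, elimination or C5 epimerisation can intervene, and the proton that would quench the organometallic of step 5 is removed.

Step 5
Reactants: 8 silyl ether ketone
Product: 10 (1S,4R,5S)-2-(1-hydroxybut-2-yn-1-yl)-1-isopropyl-3-methyl-3-[1-(trimethylsilyl)vinyl]cyclopentan-1-ol, C4-OH cis and isopropyl trans to the C5 side chain (C6 epimers), via tertiary carbinol silyl ether 9 (not isolated)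
Conditions: anhydrous CeCl3 (3 equiv), i-PrMgCl (3 equiv), THF, −78 → −20 °C; then 1 M HCl, THF, rt
Reagents that add atoms: isopropylmagnesium chloride, CC(C)[Mg]Cl
Why: In this organocerium 1,2-addition the weakly basic, oxophilic isopropylcerium reagent suppresses enolisation, β-silyloxy elimination and β-hydride reduction of the hindered cyclopentanone and attacks C4 from the face opposite the adjacent C5 side chain and the pseudoaxial C1 methyl, which sets C4 with hydroxyl cis to C6, after which the acidic quench hydrolyses the triethylsilyl ether.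

Step 6
Reactants: 10 diol (C6 epimers)
Product: 11 (1S,4R,5R)-β-hydroxy ynone, 1-{2-hydroxy-2-isopropyl-5-methyl-5-[1-(trimethylsilyl)vinyl]cyclopentyl}but-2-yn-1-one
Conditions: Dess–Martin periodinane, CH2Cl2, 0 °C → rt
Reagents that add atoms: none
Why: Dess–Martin oxidation touches only the secondary propargylic carbinol, merges both C6 epimers into one ynone under near-neutral conditions that avoid retro-aldol opening or oxa-Michael closure, and leaves C5 in its more stable trans arrangement.

Step 7
Reactants: 11 ynone
Product: 12 (1S,4R,5S,6R)-propargylic diol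
Conditions: Ru[(R,R)-TsDPEN](p-cymene) (preformed amido complex, 5 mol %), i-PrOH, rt
Reagents that add atoms: none
Why: In this Noyori asymmetric transfer hydrogenation of an alkynyl ketone the (R,R)-catalyst distinguishes the slim alkynyl group from the branched C5 substituent and should give the (6R)-carbinol under base-free conditions that tolerate the free C4 hydroxyl, so C6 is set by the catalyst and not by an uncertain rotamer preference of a hydroxyl-directed hydride delivery.

Step 8
Reactants: 12 propargylic diol
Product: 14 (1S,4R,5S,6R,7Z)-8-iodoalkene diol, iodine cis to C6, via cyclic alkenylalanate 13 (not isolated)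
Conditions: Red-Al (4 equiv), THF, 0 °C → rt; EtOAc (destroys excess hydride); I2, THF, −78 → 0 °C
Reagents that add atoms: iodine, II
Why: In this alkoxide-directed trans-hydroalumination–iodinolysis, aluminium bound to O6 delivers hydride to C7 and ends on C8 in a five-membered alanate, and iodine replaces it with retention, which gives the Z geometry the cycloheptene needs.

Step 9
Reactants: 15 4-hydroxybenzoic acid
Product: 17 4-(triisopropylsilyloxy)benzoic acid, via bis-silylated acid 16 (not isolated)
Conditions: TIPSCl (2.3 equiv), imidazole, DMF, rt; then K2CO3, THF/H2O, rt; 1 M HCl to pH 4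
Reagents that add atoms: triisopropylsilyl chloride, CC(C)[Si](Cl)(C(C)C)C(C)C
Why: Exhaustive silylation followed by selective hydrolysis of the far more labile silyl ester leaves the phenol masked by a group that withstands borane, buffered peroxide, periodinane and chromium(II) yet leaves with fluoride.

Step 10
Reactants: 14 iodoalkene diol; 17 4-(triisopropylsilyloxy)benzoic acid
Product: 18 (1S,4R,5S,6R,7Z)-C6 4-(triisopropylsilyloxy)benzoate
Conditions: DCC, DMAP, CH2Cl2, 0 °C → rt
Reagents that add atoms: none
Why: Steglich esterification acylates the secondary allylic C6 hydroxyl with retention while the tertiary C4 hydroxyl is too hindered to react, and the ester also serves as the protecting group for O6.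

Step 11
Reactants: 18 ester
Product: 20 β-hydroxysilane, C1–CH(SiMe3)–CH2OH (C10 epimers, other centres as in 18), via B-alkyl-9-BBN adduct 19 (not isolated)
Conditions: 9-BBN (3 equiv), THF, 0 → 45 °C; then 30 % H2O2, pH 7 phosphate buffer, 0 °C → rt
Reagents that add atoms: hydrogen peroxide, OO
Why: In this hydroboration–oxidation boron adds to the unhindered terminal C9 of the 1,1-disubstituted vinylsilane while the deactivated trisubstituted iodoalkene and the ester are left alone, whereas the customary epoxidation–acid unmasking of a vinylsilane is avoided because it would place the carbonyl on C10.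

Step 12
Reactants: 20 β-hydroxysilane
Product: 22 (1R,4R,5S,6R,7Z)-iodo aldehyde, C1–CH2–CHO, via alpha-silyl aldehyde 21 (not isolated)
Conditions: Dess–Martin periodinane, CH2Cl2, 0 °C → rt; then THF/10 % aq. citric acid, rt
Reagents that add atoms: none
Why: Dess–Martin oxidation gives an α-trimethylsilyl aldehyde, a class that loses silicon readily by nucleophile-assisted C–Si cleavage to the enol, so mild aqueous acid should deliver the C10 methylene aldehyde and erase the inconsequential C10 stereocentre.

Step 13
Reactants: 22 iodo aldehyde
Product: 23 (1R,4R,5S,6S)-trans-fused hydroazulene allylic alcohol (C9 epimers)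
Conditions: CrCl2 (8 equiv), NiCl2 (2 mol % of Cr), degassed DMF, 0.005 M, rt
Reagents that add atoms: none
Why: In this intramolecular Nozaki–Hiyama–Kishi reaction nickel inserts into the C8–I bond and transmetalation gives an alkenylchromium(III) species that keeps the alkene geometry and adds only to the aldehyde, tolerating the ester, the tertiary alcohol and the aryl silyl ether, while high dilution favours the seven-membered ring and the C9 configuration is irrelevant.

Step 14
Reactants: 23 allylic alcohol
Product: 24 O-triisopropylsilyl lancerodiol p-hydroxybenzoate (1R,4R,5S,6S)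
Conditions: Dess–Martin periodinane, CH2Cl2, 0 °C → rt
Reagents that add atoms: none
Why: Dess–Martin oxidation of the secondary allylic alcohol gives the conjugated enone and removes the C9 stereocentre, and the tertiary alcohol cannot be oxidised.

Step 15
Reactants: 24 silyl-protected enone
Product: 25 lancerodiol p-hydroxybenzoate
Conditions: TBAF (1.1 equiv), AcOH (1.1 equiv), THF, 0 °C
Reagents that add atoms: none
Why: Fluoride-mediated desilylation cleaves the aryl silyl ether rapidly because the phenoxide is a good leaving group on silicon, and the acetic acid buffer prevents base-induced ester cleavage or enone isomerisation.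

Compound list
1 | trimethylsilylacetylene | C#C[Si](C)(C)C | starting material
2 | diisobutyl[1-(trimethylsilyl)vinyl]alane | C=C([Si](C)(C)C)[Al](CC(C)C)CC(C)C | intermediate
3 | but-2-yn-1-ol | CC#CCO | starting material
4 | but-2-ynal | CC#CC=O | intermediate
5 | 3-methylcyclopent-2-en-1-one | CC1=CC(=O)CC1 | starting material
6 | diisobutylaluminium C4=C5 enolate of (S)-3-methyl-3-[1-(trimethylsilyl)vinyl]cyclopentanone | C=C([Si](C)(C)C)[C@@]1(C)CCC(O[Al](CC(C)C)CC(C)C)=C1 | intermediate
7 | (2S,3S)-2-(1-hydroxybut-2-yn-1-yl)-3-methyl-3-[1-(trimethylsilyl)vinyl]cyclopentan-1-one, C6 epimers | CC#CC(O)[C@H]1C(=O)CC[C@]1(C)C(=C)[Si](C)(C)C | intermediate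
8 | C6 triethylsilyl ether of 7 | CC#CC(O[Si](CC)(CC)CC)[C@H]1C(=O)CC[C@]1(C)C(=C)[Si](C)(C)C | intermediate
9 | (1S,4R,5S)-C4 isopropyl carbinol, C6 triethylsilyl ether | CC#CC(O[Si](CC)(CC)CC)[C@@H]1[C@](C)(CC[C@@]1(O)C(C)C)C(=C)[Si](C)(C)C | intermediate
10 | (1S,4R,5S)-C4,C6-diol, C6 epimers | CC#CC(O)[C@@H]1[C@](C)(CC[C@@]1(O)C(C)C)C(=C)[Si](C)(C)C | intermediate
11 | (1S,4R,5R)-C4-hydroxy C6-ynone | CC#CC(=O)[C@@H]1[C@](C)(CC[C@@]1(O)C(C)C)C(=C)[Si](C)(C)C | intermediate
12 | (1S,4R,5S,6R)-propargylic diol | CC#C[C@H](O)[C@@H]1[C@](C)(CC[C@@]1(O)C(C)C)C(=C)[Si](C)(C)C | intermediate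
13 | disodium salt of the cyclic O6–Al–C8 alkenylalanate, O4 bound as hydridoalkoxyalanate | C/C1=C/[C@H](O[Al-]1(OCCOC)OCCOC)[C@@H]2[C@](C)(CC[C@@]2(O[AlH-](OCCOC)OCCOC)C(C)C)C(=C)[Si](C)(C)C.[Na+].[Na+] | intermediate
14 | (1S,4R,5S,6R,7Z)-8-iodoalkene diol | C/C(I)=C/[C@H](O)[C@@H]1[C@](C)(CC[C@@]1(O)C(C)C)C(=C)[Si](C)(C)C | intermediate
15 | 4-hydroxybenzoic acid | OC(=O)c1ccc(O)cc1 | starting material
16 | triisopropylsilyl 4-(triisopropylsilyloxy)benzoate | CC(C)[Si](C(C)C)(C(C)C)OC(=O)c1ccc(O[Si](C(C)C)(C(C)C)C(C)C)cc1 | intermediate
17 | 4-(triisopropylsilyloxy)benzoic acid | OC(=O)c1ccc(O[Si](C(C)C)(C(C)C)C(C)C)cc1 | intermediate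
18 | C6 4-(triisopropylsilyloxy)benzoate of 14 | C/C(I)=C/[C@H](OC(=O)c1ccc(O[Si](C(C)C)(C(C)C)C(C)C)cc1)[C@@H]2[C@](C)(CC[C@@]2(O)C(C)C)C(=C)[Si](C)(C)C | intermediate
19 | C9 B-alkyl-9-borabicyclo[3.3.1]nonane adduct of 18 | C/C(I)=C/[C@H](OC(=O)c1ccc(O[Si](C(C)C)(C(C)C)C(C)C)cc1)[C@@H]2[C@](C)(CC[C@@]2(O)C(C)C)C([Si](C)(C)C)CB3C4CCCC3CCC4 | intermediate
20 | β-hydroxysilane, C10 trimethylsilyl, C9 primary alcohol (C10 epimers) | C/C(I)=C/[C@H](OC(=O)c1ccc(O[Si](C(C)C)(C(C)C)C(C)C)cc1)[C@@H]2[C@](C)(CC[C@@]2(O)C(C)C)C([Si](C)(C)C)CO | intermediate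
21 | α-trimethylsilyl C9 aldehyde | C/C(I)=C/[C@H](OC(=O)c1ccc(O[Si](C(C)C)(C(C)C)C(C)C)cc1)[C@@H]2[C@](C)(CC[C@@]2(O)C(C)C)C([Si](C)(C)C)C=O | intermediate
22 | (1R,4R,5S,6R,7Z)-iodo aldehyde | C/C(I)=C/[C@H](OC(=O)c1ccc(O[Si](C(C)C)(C(C)C)C(C)C)cc1)[C@@H]2[C@](C)(CC[C@@]2(O)C(C)C)CC=O | intermediate
23 | (1R,4R,5S,6S)-4,9-dihydroxydauc-7-en-6-yl 4-(triisopropylsilyloxy)benzoate, C9 epimers | CC1=C[C@H](OC(=O)c3ccc(O[Si](C(C)C)(C(C)C)C(C)C)cc3)[C@@H]2[C@](C)(CC[C@@]2(O)C(C)C)CC1O | intermediate
24 | (1R,4R,5S,6S)-4-hydroxy-9-oxodauc-7-en-6-yl 4-(triisopropylsilyloxy)benzoate | CC1=C[C@H](OC(=O)c3ccc(O[Si](C(C)C)(C(C)C)C(C)C)cc3)[C@@H]2[C@](C)(CC[C@@]2(O)C(C)C)CC1=O | intermediate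
25 | lancerodiol p-hydroxybenzoate, (1R,4R,5S,6S)-4-hydroxy-9-oxodauc-7-en-6-yl 4-hydroxybenzoate | CC1=C[C@H](OC(=O)c2ccc(O)cc2)[C@@H]2[C@](C)(CC[C@@]2(O)C(C)C)CC1=O | target

Total steps: 15. Longest linear sequence: 13 (steps 1, 3–8, 10–15).

Steps most likely to fail

Step 3. The aluminium enolate is flanked by the new quaternary carbon and solvated by THF. It may add to the ynal too slowly, so that surplus alane consumes the aldehyde by 1,2-alkenylation or hydride transfer and the enolate is merely protonated on work-up. The fallback sets out from 5 and 2 and comes back at 7. The same copper-catalysed addition is run, but 6 is quenched with triethylsilyl triflate and isolated as the triethylsilyl enol ether F1, which keeps the C4=C5 regiochemistry. A Mukaiyama aldol addition of F1 to 4 (BF3·OEt2, CH2Cl2, −78 °C) then forms the same C5–C6 bond through an open transition state. The facial bias away from the silylvinyl group is unchanged, and hydrolytic work-up gives 7.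

Step 5. Three processes can compete with the addition: enolisation with loss of the β-silyloxy group, hydride transfer from the isopropyl reagent, and eroded facial selectivity at C4, because the 1-silylvinyl group shields part of the lower face. The fallback sets out from 8 and comes back at 10.
- Kinetic deprotonation at C3 (KHMDS, −78 °C) and triflation with N-phenyltriflimide give the enol triflate F2.
- Coupling with lithium diisopropylcuprate gives the isopropylcyclopentene F3.
- Dilute acid removes the silyl group to give the homoallylic alcohol F4.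
- Vanadium-catalysed hydroxyl-directed epoxidation (VO(acac)2, t-BuOOH) delivers oxygen to the ring face that carries the C5 side chain, giving the epoxy alcohol F5.
- LiEt3BH opens the epoxide at the secondary C3, leaving the C4 hydroxyl cis to C6 as in 10.

Step 11. The silicon-bearing carbinol may undergo Peterson elimination during the oxidative work-up or on silica. Material would then be spread over silylated and desilylated species, and the subsequent oxidation would become unclean. The fallback sets out from 18 and comes back at 22. Crude 20 from the same hydroboration–oxidation is mesylated (MsCl, Et3N, CH2Cl2, 0 °C → rt), and the β-silyl sulfonate collapses by a Peterson-type anti elimination to the C1 vinyl compound F6. This unhindered monosubstituted alkene is hydroborated a second time with 9-BBN and oxidised with buffered peroxide to the primary alcohol F7. Dess–Martin oxidation of F7 gives 22 without any α-silyl aldehyde.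

Further compounds
F1 | step 3 | triethylsilyl C4=C5 enol ether of (S)-3-methyl-3-[1-(trimethylsilyl)vinyl]cyclopentanone | C=C([Si](C)(C)C)[C@@]1(C)CCC(O[Si](CC)(CC)CC)=C1
F2 | step 5 | C3=C4 enol triflate of 8 | CC#CC(O[Si](CC)(CC)CC)[C@@H]1[C@](C)(CC=C1OS(=O)(=O)C(F)(F)F)C(=C)[Si](C)(C)C
F3 | step 5 | C4-isopropyl C3=C4 cyclopentene, C6 triethylsilyl ether | CC#CC(O[Si](CC)(CC)CC)[C@@H]1[C@](C)(CC=C1C(C)C)C(=C)[Si](C)(C)C
F4 | step 5 | C4-isopropyl C3=C4 cyclopentene, free C6 homoallylic alcohol | CC#CC(O)[C@@H]1[C@](C)(CC=C1C(C)C)C(=C)[Si](C)(C)C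
F5 | step 5 | C3,C4-epoxide on the face of the C5 side chain, free C6 alcohol | CC#CC(O)[C@@H]1[C@](C)(C[C@@H]2O[C@]12C(C)C)C(=C)[Si](C)(C)C
F6 | step 11 | C1 vinyl analogue of 18 | C/C(I)=C/[C@H](OC(=O)c1ccc(O[Si](C(C)C)(C(C)C)C(C)C)cc1)[C@@H]2[C@](C)(CC[C@@]2(O)C(C)C)C=C
F7 | step 11 | C9 primary alcohol, C10 methylene | C/C(I)=C/[C@H](OC(=O)c1ccc(O[Si](C(C)C)(C(C)C)C(C)C)cc1)[C@@H]2[C@](C)(CC[C@@]2(O)C(C)C)CCO
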